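## The problem

The target is a 3,3'-linked biflavanone: two 5,7-dihydroxychroman-4-one units joined through their C3 carbons. Unit A (unprimed) carries a 4-methoxyphenyl group at C2 and unit B (primed) a 4-hydroxyphenyl group at C2'. The descriptors of the structure read (2S,3S,2'R,3'S), so unit A is 2,3-cis and unit B is 2',3'-trans. The two halves therefore differ in constitution and in relative configuration and cannot come from dimerising one flavanone. The central C3–C3' bond joins two tertiary carbons, each α to an aryl ketone and next to a benzylic C–O centre, and no finished flavanone half reliably controls the configuration of the other. Both C3–H bonds are enolisable, the cis unit is the less stable epimer, and base opens a flavanone by β-elimination of the phenoxide, so late intermediates tolerate neither strong base nor acid that ionises the 4-alkoxybenzylic C2–O bonds. Of the six phenolic oxygens outside the pyranone rings exactly one, on the aryl group of unit A, must end as a methyl ether. The enabling feature is the chain C2–C3–C3'–C2', with aryl groups on the end carbons and the carbonyl carbons C4 and C4' on the inner ones: if O1 and O1' are replaced by the two carbons of an alkene, it is a 3,6-diaryl-4,5-diacylcyclohexene whose cis-diaryl/trans-diacyl pattern is what an (E,E)-diene and an (E)-dienophile give in an endo Diels–Alder reaction.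

## Retrosynthesis

**Deprotection.** Target 27 is traced to its pentabenzyl ether 26 by cutting five O–benzyl bonds. Benzyl is used for every oxygen that ends as OH because hydrogenolysis is neutral and touches neither the methyl ether nor the epimerisable cis unit. The forward step only has to stop before the benzylic C2–O1 bonds are reduced.

**Aryl–oxygen bonds.** In 26 the bonds O1–C8a and O1'–C8a' are cut, giving the open diol diketone 25 with a fluorine at each future C8a. The neighbouring cut, O1–C2 (oxa-Michael closure of a chalcone), would create C2 and C2' under thermodynamic control and could not give the cis unit. Cutting on the aryl side keeps C2 and C2' as preformed carbinol centres and makes ring closure a stereochemically silent nucleophilic aromatic substitution ortho to each ketone. The forward step must close both six-membered rings before the β-hydroxy ketones fragment.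

**Carbon for oxygen, and the ring.** The two benzylic alcohols of 25 are traced to the aldehydes of 23, since a Baeyer–Villiger oxidation replaces each formyl carbon by oxygen with retention. Joining the two formyl carbons of 23 as an alkene gives cyclohexene 22, which ozonolysis cuts in the forward direction. This exchanges two C–O stereocentres around a crowded C3–C3' bond for four ring carbons of a cyclohexene, a pattern with a direct construction. The forward steps need an alkene cleavage that spares the alkoxyarenes, and aldehydes that are oxidised before they epimerise.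

**Second ketone and the methyl ether.** The methyl ether of 22 is traced to pivalate 20; the ester is needed for the cycloaddition and is exchanged here, before any flavanone ring exists. The bond C4'–C4a' of 20 is cut to thioester 19 and arylzinc chloride 11, joined in a Fukuyama coupling. 19 comes from imide 18 by thiolate exchange. Carrying one carbonyl as an imide, not as a second aroyl group, gives the Cu(OTf)2–bis(oxazoline) complex its two-point binding site. The forward steps need neutral conditions that leave the first ketone and the centres α to both carbonyls alone.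

**Cyclohexene.** Adduct 18 is cut at C2–C3 and C2'–C3' into diene 6 and dienophile 17. This cut makes both bonds at the congested centre pair and all four stereocentres in one step, with the relative configuration taken from two alkene geometries. A stepwise Michael/aldol assembly of the same chain would have to control each centre separately. The forward reaction must put the imide endo, add to one face of 17, and join the pivaloyloxyphenyl terminus of 6 to the carbon β to the imide.

**Dienophile.** 17 is cut at the N–acyl bond to acid 14 and oxazolidin-2-one 15. 14 comes from ester 13, whose aryl–carbonyl bond is cut to arylzinc chloride 11 and acid chloride 12. An organometallic acylation is preferred to a Friedel–Crafts acylation because strong Lewis acids cleave a benzyl ether ortho to the new ketone. The same reagent 11 supplies both aroyl groups of the route, so it is prepared as a stock solution.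

**Arylzinc reagent.** The carbon–zinc bond of 11 is traced through arylmagnesium chloride 10 to the carbon–iodine bond of 9. 9 comes from fluoroarene 8 by iodination, and 8 from 1,3,5-trifluorobenzene 7 by two substitutions. The forward steps must place the iodine between fluorine and one benzyloxy group and must keep the ortho-fluoro organometallic cold enough that it does not lose fluoride.

**Diene.** The central double bond of 6 is cut to allylic phosphonate 5 and aldehyde 2. 5 comes from allylic alcohol 4 and this from 4-(benzyloxy)benzaldehyde 3; 2 is the pivalate of 4-hydroxybenzaldehyde 1. The olefination must give the (E,E)-diene and tolerate the aryl ester.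

## Roads not taken

**Alternative 1:** The cut runs through unit B on the aryl side: O1'–C8a', C4'–C4a' and O1'–C2' are broken, leading back to the α-substituted cinnamic acid A2 and the aryne released from silyl triflate A3. In the forward key step the carboxylate of A2 adds to the aryne carbon remote from the neighbouring benzyloxy group. The aryl anion takes over the acyl group (net insertion into the C–O bond), and the phenoxide closes onto C2' by oxa-Michael addition to give A1, in which C4 of unit A is still a silyl-protected alcohol.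
- Merits: three bonds and the whole pyranone of unit B form in one flask, with no fluorinated ketone, no substitution on an electron-rich ring and no ring cleavage. The trans relation in unit B is the thermodynamic outcome of a reversible closure.
- Weak points: the acid carbonyl of A2 sits on a fully substituted alkene carbon next to C3, where acyl transfer competes poorly with simple O-arylation. C2' and C3' are set (C3' by enolate protonation) only under the influence of unit A, so the relation between the halves rests on substrate control of unknown sense. Unit A must first be made as an enantiopure cis-2,3-disubstituted chromane. C4 must afterwards be desilylated and oxidised, because a cis flavanone ketone would not survive the basic fluoride medium.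
- Comparison: this road is more convergent at the end and avoids the detour through aldehydes. The chosen plan sets against it that all four centres are fixed together by alkene geometry, endo topology and one catalyst.

**Alternative 2:** The cut is C2–C3 of unit A. The precursor is diazo ketone A5, in which C3 is the diazo carbon and the future C2 is the methylene of a 4-methoxybenzyl ether on O1. With Rh2(OAc)4 the carbenoid inserts into the benzylic C–H bond next to oxygen and closes the pyranone of unit A to give A4.
- Merits: the sensitive cis unit is made last, under neutral conditions, by a reaction type that favours the cis-2,3 product kinetically. The C–H bond is doubly activated. On this point the road is better than the chosen plan, whose cis unit forms in a basic medium.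
- Weak points: the carbenoid carbon carries C3' with a β-hydrogen, and 1,2-hydride shift to the enone, the usual escape of α-alkyl diazo ketones, would erase C3'. Making A5 needs an activated (deformylative) diazo transfer next to a crowded centre. The face of insertion relative to unit B must be enforced by a chiral catalyst such as Rh2(PTTL)4 of the appropriate hand, with or against the bias of C3'. O5 has to be a silyl ether to remove a competing benzylic C–H bond. Unit B and the C3–C3' bond must already exist.
- Comparison: the chosen plan sets against the milder closure that it has no diazo intermediate and that its inter-unit configuration is not left to a matched or mismatched catalyst–substrate pair.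

**Alternative 3:** The cut is O1'–C2'. The precursor A7 has a 4-hydroxybenzyl group on C3' and a free ortho phenol on the aryl ketone of unit B. DDQ dehydrogenates the 4-hydroxybenzyl group to a para-quinone methide and the phenol adds to C2', giving A6.
- Merits: the free 4'-OH of unit B is the trigger, so the two aryl groups are told apart by the chemistry itself. This is better than the chosen plan, which needs a pivalate-to-methyl exchange. The conditions are neutral and the trans unit is favoured.
- Weak points: only C2' is made. C2, C3, C3' and the C3–C3' bond are moved unsolved into A7. The quinone methide has an acidic hydrogen at C3' and can tautomerise to a benzylidene ketone, which loses C3'. DDQ can also dehydrogenate flavanones and attack benzyl ethers. Control at C2' is substrate control only.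
- Comparison: the chosen plan sets against the biomimetic closure that it solves the C3–C3' problem, which this road assumes.

Key step: step 11

Remark: ethyl (2E)-4-chloro-4-oxobut-2-enoate (12), oxazolidin-2-one (15) and the (S,S)-tert-butyl bis(oxazoline) ligand are taken as purchasable. Arylzinc chloride 11 is made in step 7 as a titrated THF solution kept cold under argon and is drawn on in steps 8 and 13; a fresh batch by the same procedure is used if the stock has aged.

## Route

Step 1
Reactants: 1 4-hydroxybenzaldehyde
Product: 2 4-formylphenyl pivalate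
Conditions: PivCl, Et3N, DMAP (cat.), CH2Cl2, 0 °C → rt
Reagents that add atoms: pivaloyl chloride, CC(C)(C)C(=O)Cl
Why: Esterification of a phenol under nucleophilic catalysis; the pivalate makes this aryl ring the electron-poorer one for the cycloaddition and is hindered enough to survive the olefination base.

Step 2
Reactants: 3 4-(benzyloxy)benzaldehyde
Product: 4 1-[4-(benzyloxy)phenyl]prop-2-en-1-ol (racemic)
Conditions: CH2=CHMgBr, THF, 0 °C; aq. NH4Cl
Reagents that add atoms: vinylmagnesium bromide, C=C[Mg]Br
Why: Grignard 1,2-addition to an aromatic aldehyde; the carbinol centre is racemic and disappears in the next step.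

Step 3
Reactants: 4 1-[4-(benzyloxy)phenyl]prop-2-en-1-ol
Product: 5 diethyl [(2E)-3-[4-(benzyloxy)phenyl]prop-2-en-1-yl]phosphonate
Conditions: P(OEt)3, ZnI2, toluene, reflux
Reagents that add atoms: triethyl phosphite, CCOP(OCC)OCC
Why: ZnI2-promoted conversion of an allylic alcohol into a phosphonate (Michaelis–Arbuzov type); ionisation to the 4-benzyloxycinnamyl cation and capture at the unhindered terminus should give the conjugated (E)-phosphonate.

Step 4
Reactants: 5 diethyl [(2E)-3-[4-(benzyloxy)phenyl]prop-2-en-1-yl]phosphonate; 2 4-formylphenyl pivalate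
Product: 6 (1E,3E)-1-[4-(benzyloxy)phenyl]-4-[4-(pivaloyloxy)phenyl]buta-1,3-diene
Conditions: LiN(SiMe3)2, THF, −78 °C; then 2, −78 °C → rt
Reagents that add atoms: none
Why: Horner–Wadsworth–Emmons olefination of a stabilised allylic phosphonate anion with an aromatic aldehyde, which forms the new double bond (E) and keeps the existing one; the non-nucleophilic amide base leaves the aryl pivalate intact.

Step 5
Reactants: 7 1,3,5-trifluorobenzene
Product: 8 1,3-bis(benzyloxy)-5-fluorobenzene
Conditions: BnOH, NaH, NMP, 0 °C → 100 °C (sealed vessel)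
Reagents that add atoms: benzyl alcohol, OCc1ccccc1
Why: Twofold nucleophilic aromatic substitution; each fluorine is activated by the meta fluorines, and the third substitution is much slower once two alkoxy groups are present, so stoichiometry should stop the reaction at the monofluoride.

Step 6
Reactants: 8 1,3-bis(benzyloxy)-5-fluorobenzene
Product: 9 1,5-bis(benzyloxy)-3-fluoro-2-iodobenzene
Conditions: NIS, CF3CO2H (cat.), MeCN, 0 °C → rt
Reagents that add atoms: N-iodosuccinimide, O=C1CCC(=O)N1I
Why: Electrophilic aromatic iodination; the position para to one benzyloxy group and next to the small fluorine should be attacked in preference to the position flanked by both benzyloxy groups.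

Step 7
Reactants: 9 1,5-bis(benzyloxy)-3-fluoro-2-iodobenzene
Product: 11 [2,4-bis(benzyloxy)-6-fluorophenyl]zinc chloride as a titrated THF solution, via arylmagnesium chloride 10 (not isolated)
Conditions: i-PrMgCl·LiCl, THF, −30 °C; then ZnCl2 (THF), −30 → 0 °C; titrated with I2, stored at 0 °C under Ar
Reagents that add atoms: zinc chloride, Cl[Zn]Cl
Why: Iodine–magnesium exchange (turbo-Grignard), assisted by the ortho fluorine and ortho alkoxy group, followed by transmetalation to zinc. Below 0 °C the ortho-fluoro arylmagnesium species should not eliminate to an aryne, and the arylzinc chloride is stable enough to be stored and used in portions.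

Step 8
Reactants: 11 [2,4-bis(benzyloxy)-6-fluorophenyl]zinc chloride; 12 ethyl (2E)-4-chloro-4-oxobut-2-enoate
Product: 13 ethyl (2E)-4-[2,4-bis(benzyloxy)-6-fluorophenyl]-4-oxobut-2-enoate
Conditions: Pd(PPh3)4 (5 mol %), THF, 0 °C → rt
Reagents that add atoms: none
Why: Negishi acylation of an acid chloride; the arylzinc tolerates the ester and does not add to the enone, and the (E) geometry of 12 is kept. No Lewis acid strong enough to cleave the benzyl ethers is present.

Step 9
Reactants: 13 ethyl (2E)-4-[2,4-bis(benzyloxy)-6-fluorophenyl]-4-oxobut-2-enoate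
Product: 14 (2E)-4-[2,4-bis(benzyloxy)-6-fluorophenyl]-4-oxobut-2-enoic acid
Conditions: LiOH, THF/H2O, 0 °C; then 1 M HCl
Reagents that add atoms: water, O (delivered as hydroxide from LiOH, [Li+].[OH-])
Why: Saponification of an ethyl ester at 0 °C, where hydroxide should attack the ester faster than it adds to the enone or displaces fluoride.

Step 10
Reactants: 14 (2E)-4-[2,4-bis(benzyloxy)-6-fluorophenyl]-4-oxobut-2-enoic acid; 15 oxazolidin-2-one
Product: 17 3-[(2E)-4-[2,4-bis(benzyloxy)-6-fluorophenyl]-4-oxobut-2-enoyl]oxazolidin-2-one, via mixed pivalic anhydride 16 (not isolated)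
Conditions: PivCl, Et3N, THF, −20 °C; then 15, LiCl, −20 °C → rt
Reagents that add atoms: none
Why: N-Acylation of an oxazolidinone by a mixed pivalic anhydride with LiCl/Et3N; the nucleophile attacks the less hindered enoyl carbonyl and no strong base that could add to the enone is needed.

Step 11
Reactants: 6 (1E,3E)-1-[4-(benzyloxy)phenyl]-4-[4-(pivaloyloxy)phenyl]buta-1,3-diene; 17 3-[(2E)-4-[2,4-bis(benzyloxy)-6-fluorophenyl]-4-oxobut-2-enoyl]oxazolidin-2-one
Product: 18 3-{[(1R,2R,5S,6R)-6-[2,4-bis(benzyloxy)-6-fluorobenzoyl]-2-[4-(benzyloxy)phenyl]-5-[4-(pivaloyloxy)phenyl]cyclohex-3-en-1-yl]carbonyl}oxazolidin-2-one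
Conditions: Cu(OTf)2 (10 mol %), (S,S)-t-Bu-box (11 mol %), 4 Å MS, CH2Cl2, −20 °C → rt
Reagents that add atoms: none
Why: The cationic complex of divalent copper formed from Cu(OTf)2 and the (S,S)-tert-butyl bis(oxazoline) binds both imide carbonyls of 17 in a square-planar chelate, holds the enoyl unit s-cis and lowers its LUMO, so that the s-cis conformer of 6 adds in a concerted, asynchronous, suprafacial [4+2] cycloaddition; the closest known reaction type is the Cu(OTf)2–bis(oxazoline)-catalysed Diels–Alder reaction of fumarate-type acyl oxazolidinones with 1-aryl butadienes. The cyclohexene is closed by intermolecular cycloaddition, both ring bonds (C2–C3 and C2'–C3') forming in the same step. The cis relation of the aryl-bearing centres C2 and C2' follows from the (E,E) geometry of 6, and the trans relation of C3 and C3' from the (E) geometry of 17. The endo rule places the copper-bound imide carbonyl under the diene, so the imide ends up cis to both aryl groups and the free aroyl group trans to them, which later becomes trans unit B and cis unit A. The absolute configuration comes from the ligand: the tert-butyl group beside the s-cis alkene covers the Si face of the imide α-carbon, the diene adds to the Re face, C3' (ring C1) becomes R and the other three centres follow from the suprafacial endo geometry. Regiochemistry requires the carbon β to the chelated imide, the most electrophilic site, to bond first to the diene terminus that bears the 4-pivaloyloxyphenyl group. The 4-benzyloxyphenyl group at the other terminus stabilises the positive charge that builds up there far better than the acyloxy-substituted ring, and this should secure the orientation.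

Step 12
Reactants: 18 cycloadduct imide
Product: 19 S-ethyl (1R,2R,5S,6R)-6-[2,4-bis(benzyloxy)-6-fluorobenzoyl]-2-[4-(benzyloxy)phenyl]-5-[4-(pivaloyloxy)phenyl]cyclohex-3-ene-1-carbothioate
Conditions: EtSH, n-BuLi, THF, 0 °C; aq. NH4Cl
Reagents that add atoms: ethanethiol, CCS
Why: Transthioesterification of an N-acyl oxazolidinone by LiSEt, which attacks the exocyclic carbonyl; the thiolate is too weakly basic to epimerise C3 or C3' and at 0 °C should leave the hindered aryl pivalate.

Step 13
Reactants: 19 S-ethyl thioester; 11 [2,4-bis(benzyloxy)-6-fluorophenyl]zinc chloride (THF solution from step 7)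
Product: 20 4-{(1S,4R,5R,6R)-5,6-bis[2,4-bis(benzyloxy)-6-fluorobenzoyl]-4-[4-(benzyloxy)phenyl]cyclohex-2-en-1-yl}phenyl pivalate
Conditions: PdCl2(PPh3)2 (10 mol %), THF/toluene, rt
Reagents that add atoms: none
Why: Fukuyama ketone synthesis: zerovalent palladium generated from PdCl2(PPh3)2 inserts into the C–S bond, the arylzinc transmetalates and reductive elimination gives the ketone. The medium is neutral, so the first ketone, the pivalate and the centres α to both carbonyls should not be touched.

Step 14
Reactants: 20 diketone pivalate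
Product: 22 [(1R,2R,3S,6R)-6-[4-(benzyloxy)phenyl]-3-(4-methoxyphenyl)cyclohex-4-ene-1,2-diyl]bis{[2,4-bis(benzyloxy)-6-fluorophenyl]methanone}, via free phenol 21 (not isolated)
Conditions: K2CO3, MeOH/THF, rt; evaporate; then MeI, DMF, rt
Reagents that add atoms: iodomethane, CI
Why: Methanolysis of the aryl ester followed by Williamson methylation of the phenoxide without isolation. It is placed here, before any flavanone ring exists, because the two crowded ketones have no β-leaving group and should enolise only slowly under carbonate.

Step 15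
Reactants: 22 methyl ether cyclohexene
Product: 23 (2S,3R,4R,5R)-3,4-bis[2,4-bis(benzyloxy)-6-fluorobenzoyl]-5-[4-(benzyloxy)phenyl]-2-(4-methoxyphenyl)hexanedial
Conditions: O3 (1 equiv., metered), NaHCO3, CH2Cl2/MeOH, −78 °C; then Me2S, −78 °C → rt; used at once
Reagents that add atoms: ozone, [O-][O+]=O
Why: Ozonolysis of the only alkene with reductive work-up; the cis-disubstituted ring alkene should react far faster than the alkoxyarenes, and the buffered, neutral work-up should leave the two α-aryl aldehyde centres unchanged.

Step 16
Reactants: 23 dialdehyde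
Product: 25 (2S,3S)-1,4-bis[2,4-bis(benzyloxy)-6-fluorophenyl]-2-{(R)-[4-(benzyloxy)phenyl](hydroxy)methyl}-3-[(S)-hydroxy(4-methoxyphenyl)methyl]butane-1,4-dione, via bis-formate 24 (not isolated)
Conditions: mCPBA, Na2HPO4, CH2Cl2, 0 °C → rt; aq. Na2S2O3 wash; then KHCO3, MeOH/THF, 0 °C
Reagents that add atoms: 3-chloroperoxybenzoic acid, OOC(=O)c1cccc(Cl)c1
Why: Baeyer–Villiger oxidation of the two aldehydes: the secondary benzylic carbon migrates in preference to hydrogen and with retention, turning C2–CHO and C2'–CHO into formates. Hydrogencarbonate in methanol then removes the formates by transesterification without enolising the ketones. The crowded aryl ketones should react with the peracid much more slowly than the aldehydes, and the buffer prevents ionisation of the 4-alkoxybenzylic formates.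

Step 17
Reactants: 25 diol diketone
Product: 26 (2S,3S,2'R,3'S)-5,5',7,7'-tetrakis(benzyloxy)-2'-[4-(benzyloxy)phenyl]-2-(4-methoxyphenyl)-[3,3'-bichromane]-4,4'-dione
Conditions: Cs2CO3, DMF, 0 °C → rt; pH 7 buffer quench
Reagents that add atoms: none
Why: Twofold intramolecular nucleophilic aromatic substitution (addition–elimination): each alkoxide attacks the fluorine-bearing carbon ortho to its own ketone through a six-membered transition state, faster than the seven-membered closure onto the other ring, and both benzyloxy groups sit meta to fluorine, off the carbons that carry the Meisenheimer charge. No stereocentre takes part, so C2, C3, C3' and C2' keep the configuration set in step 11.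

Step 18
Reactants: 26 pentabenzyl ether
Product: 27 (2S,3S,2'R,3'S)-5,5',7,7'-tetrahydroxy-2'-(4-hydroxyphenyl)-2-(4-methoxyphenyl)-[3,3'-bichromane]-4,4'-dione (CNP0196568.4)
Conditions: H2 (1 atm), Pd/C, EtOAc/MeOH, rt
Reagents that add atoms: none
Why: Hydrogenolysis of the five benzyl ethers over Pd/C under neutral conditions; the methyl ether, the ketones and the stereocentres should not be affected.

## Compound list

1 | 4-hydroxybenzaldehyde | O=Cc1ccc(O)cc1 | starting material
2 | 4-formylphenyl pivalate | CC(C)(C)C(=O)Oc1ccc(C=O)cc1 | intermediate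
3 | 4-(benzyloxy)benzaldehyde | O=Cc1ccc(OCc2ccccc2)cc1 | starting material
4 | 1-[4-(benzyloxy)phenyl]prop-2-en-1-ol (racemic) | C=CC(O)c1ccc(OCc2ccccc2)cc1 | intermediate
5 | diethyl [(2E)-3-[4-(benzyloxy)phenyl]prop-2-en-1-yl]phosphonate | CCOP(=O)(C/C=C/c1ccc(OCc2ccccc2)cc1)OCC | intermediate
6 | (1E,3E)-1-[4-(benzyloxy)phenyl]-4-[4-(pivaloyloxy)phenyl]buta-1,3-diene | CC(C)(C)C(=O)Oc1ccc(/C=C/C=C/c2ccc(OCc3ccccc3)cc2)cc1 | intermediate
7 | 1,3,5-trifluorobenzene | Fc1cc(F)cc(F)c1 | starting material
8 | 1,3-bis(benzyloxy)-5-fluorobenzene | Fc1cc(OCc2ccccc2)cc(OCc2ccccc2)c1 | intermediate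
9 | 1,5-bis(benzyloxy)-3-fluoro-2-iodobenzene | Fc1cc(OCc2ccccc2)cc(OCc2ccccc2)c1I | intermediate
10 | [2,4-bis(benzyloxy)-6-fluorophenyl]magnesium chloride (LiCl complex) | Fc1cc(OCc2ccccc2)cc(OCc2ccccc2)c1[Mg]Cl | intermediate
11 | [2,4-bis(benzyloxy)-6-fluorophenyl]zinc chloride (THF solution) | Fc1cc(OCc2ccccc2)cc(OCc2ccccc2)c1[Zn]Cl | intermediate
12 | ethyl (2E)-4-chloro-4-oxobut-2-enoate | CCOC(=O)/C=C/C(Cl)=O | starting material
13 | ethyl (2E)-4-[2,4-bis(benzyloxy)-6-fluorophenyl]-4-oxobut-2-enoate | CCOC(=O)/C=C/C(=O)c1c(F)cc(OCc2ccccc2)cc1OCc1ccccc1 | intermediate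
14 | (2E)-4-[2,4-bis(benzyloxy)-6-fluorophenyl]-4-oxobut-2-enoic acid | OC(=O)/C=C/C(=O)c1c(F)cc(OCc2ccccc2)cc1OCc1ccccc1 | intermediate
15 | oxazolidin-2-one | O=C1NCCO1 | starting material
16 | mixed anhydride of 14 with pivalic acid | CC(C)(C)C(=O)OC(=O)/C=C/C(=O)c1c(F)cc(OCc2ccccc2)cc1OCc1ccccc1 | intermediate
17 | 3-[(2E)-4-[2,4-bis(benzyloxy)-6-fluorophenyl]-4-oxobut-2-enoyl]oxazolidin-2-one | O=C(/C=C/C(=O)c1c(F)cc(OCc2ccccc2)cc1OCc1ccccc1)N1CCOC1=O | intermediate
18 | 3-{[(1R,2R,5S,6R)-6-[2,4-bis(benzyloxy)-6-fluorobenzoyl]-2-[4-(benzyloxy)phenyl]-5-[4-(pivaloyloxy)phenyl]cyclohex-3-en-1-yl]carbonyl}oxazolidin-2-one | CC(C)(C)C(=O)Oc1ccc([C@H]2C=C[C@@H](c3ccc(OCc4ccccc4)cc3)[C@@H](C(=O)N3CCOC3=O)[C@@H]2C(=O)c2c(F)cc(OCc3ccccc3)cc2OCc2ccccc2)cc1 | intermediate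
19 | S-ethyl (1R,2R,5S,6R)-6-[2,4-bis(benzyloxy)-6-fluorobenzoyl]-2-[4-(benzyloxy)phenyl]-5-[4-(pivaloyloxy)phenyl]cyclohex-3-ene-1-carbothioate | CC(C)(C)C(=O)Oc1ccc([C@H]2C=C[C@@H](c3ccc(OCc4ccccc4)cc3)[C@@H](C(=O)SCC)[C@@H]2C(=O)c2c(F)cc(OCc3ccccc3)cc2OCc2ccccc2)cc1 | intermediate
20 | 4-{(1S,4R,5R,6R)-5,6-bis[2,4-bis(benzyloxy)-6-fluorobenzoyl]-4-[4-(benzyloxy)phenyl]cyclohex-2-en-1-yl}phenyl pivalate | CC(C)(C)C(=O)Oc1ccc([C@H]2C=C[C@@H](c3ccc(OCc4ccccc4)cc3)[C@@H](C(=O)c3c(F)cc(OCc4ccccc4)cc3OCc3ccccc3)[C@@H]2C(=O)c2c(F)cc(OCc3ccccc3)cc2OCc2ccccc2)cc1 | intermediate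
21 | 4-{(1S,4R,5R,6R)-5,6-bis[2,4-bis(benzyloxy)-6-fluorobenzoyl]-4-[4-(benzyloxy)phenyl]cyclohex-2-en-1-yl}phenol | Oc1ccc([C@H]2C=C[C@@H](c3ccc(OCc4ccccc4)cc3)[C@@H](C(=O)c3c(F)cc(OCc4ccccc4)cc3OCc3ccccc3)[C@@H]2C(=O)c2c(F)cc(OCc3ccccc3)cc2OCc2ccccc2)cc1 | intermediate
22 | [(1R,2R,3S,6R)-6-[4-(benzyloxy)phenyl]-3-(4-methoxyphenyl)cyclohex-4-ene-1,2-diyl]bis{[2,4-bis(benzyloxy)-6-fluorophenyl]methanone} | COc1ccc([C@H]2C=C[C@@H](c3ccc(OCc4ccccc4)cc3)[C@@H](C(=O)c3c(F)cc(OCc4ccccc4)cc3OCc3ccccc3)[C@@H]2C(=O)c2c(F)cc(OCc3ccccc3)cc2OCc2ccccc2)cc1 | intermediate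
23 | (2S,3R,4R,5R)-3,4-bis[2,4-bis(benzyloxy)-6-fluorobenzoyl]-5-[4-(benzyloxy)phenyl]-2-(4-methoxyphenyl)hexanedial | COc1ccc([C@@H](C=O)[C@@H](C(=O)c2c(F)cc(OCc3ccccc3)cc2OCc2ccccc2)[C@H](C(=O)c2c(F)cc(OCc3ccccc3)cc2OCc2ccccc2)[C@@H](C=O)c2ccc(OCc3ccccc3)cc2)cc1 | intermediate
24 | bis-formate of 25 ((S)-formyloxy carbon at the 4-methoxyphenyl end, (R) at the 4-benzyloxyphenyl end, (2S,3S) backbone) | COc1ccc([C@@H](OC=O)[C@@H](C(=O)c2c(F)cc(OCc3ccccc3)cc2OCc2ccccc2)[C@H](C(=O)c2c(F)cc(OCc3ccccc3)cc2OCc2ccccc2)[C@@H](OC=O)c2ccc(OCc3ccccc3)cc2)cc1 | intermediate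
25 | (2S,3S)-1,4-bis[2,4-bis(benzyloxy)-6-fluorophenyl]-2-{(R)-[4-(benzyloxy)phenyl](hydroxy)methyl}-3-[(S)-hydroxy(4-methoxyphenyl)methyl]butane-1,4-dione | COc1ccc([C@@H](O)[C@@H](C(=O)c2c(F)cc(OCc3ccccc3)cc2OCc2ccccc2)[C@H](C(=O)c2c(F)cc(OCc3ccccc3)cc2OCc2ccccc2)[C@@H](O)c2ccc(OCc3ccccc3)cc2)cc1 | intermediate
26 | (2S,3S,2'R,3'S)-5,5',7,7'-tetrakis(benzyloxy)-2'-[4-(benzyloxy)phenyl]-2-(4-methoxyphenyl)-[3,3'-bichromane]-4,4'-dione | COc1ccc([C@H]2Oc3cc(OCc4ccccc4)cc(OCc4ccccc4)c3C(=O)[C@H]2[C@@H]2C(=O)c3c(OCc4ccccc4)cc(OCc4ccccc4)cc3O[C@H]2c2ccc(OCc3ccccc3)cc2)cc1 | intermediate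
27 | (2S,3S,2'R,3'S)-5,5',7,7'-tetrahydroxy-2'-(4-hydroxyphenyl)-2-(4-methoxyphenyl)-[3,3'-bichromane]-4,4'-dione | COc1ccc([C@H]2Oc3cc(O)cc(O)c3C(=O)[C@H]2[C@@H]2C(=O)c3c(O)cc(O)cc3O[C@H]2c2ccc(O)cc2)cc1 | target

## Step count and least certain steps

Total: 18 steps. Longest linear sequence: 14 steps (steps 5–18, from 1,3,5-trifluorobenzene 7); the diene branch (steps 1–4) joins at step 11.

**Step 11 (key step).** The most likely failure is low reactivity of the diene, which carries an aryl group on each terminus, towards the bulky chelate. An unselective background or single-point-bound pathway would then take over and erode facial selectivity. The aroyl carbonyl and its ortho benzyloxy oxygen can also compete with the imide for the divalent copper centre. The regiochemical preference rests only on the donor difference between an alkoxy- and an acyloxy-substituted ring and may be incomplete.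

Fallback: control by a covalently bound auxiliary and a stoichiometric Lewis acid. Starting from acid 14, the mixed anhydride 16 is used to acylate (R)-4-benzyloxazolidin-2-one, giving (4R)-4-benzyl-3-[(2E)-4-[2,4-bis(benzyloxy)-6-fluorophenyl]-4-oxobut-2-enoyl]oxazolidin-2-one F1. Cycloaddition of F1 with diene 6 under Et2AlCl (CH2Cl2, −78 → −20 °C) should give (4R)-4-benzyl-3-{[(1R,2R,5S,6R)-6-[2,4-bis(benzyloxy)-6-fluorobenzoyl]-2-[4-(benzyloxy)phenyl]-5-[4-(pivaloyloxy)phenyl]cyclohex-3-en-1-yl]carbonyl}oxazolidin-2-one F2. In the Et2AlCl chelate the benzyl group covers the Si face of the α-carbon, so the same Re-face, imide-endo addition is expected. LiSEt then removes the auxiliary and the sequence rejoins the route at thioester 19.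

**Step 13.** Transmetalation of a doubly ortho-substituted arylzinc onto a crowded divalent acylpalladium intermediate may be slow. Decarbonylation, protodezincation or biaryl formation could then outrun ketone formation.

Fallback: build the ketone through the least demanding electrophile. Starting from thioester 19, reduction with Et3SiH over Pd/C in acetone should give 4-{(1S,4R,5R,6R)-6-[2,4-bis(benzyloxy)-6-fluorobenzoyl]-4-[4-(benzyloxy)phenyl]-5-formylcyclohex-2-en-1-yl}phenyl pivalate F3. Addition of arylmagnesium chloride 10 (generated from 9 as in step 7, without the ZnCl2 stage) at −40 °C gives the secondary alcohol 4-{(1S,4R,5R,6R)-6-[2,4-bis(benzyloxy)-6-fluorobenzoyl]-5-{[2,4-bis(benzyloxy)-6-fluorophenyl](hydroxy)methyl}-4-[4-(benzyloxy)phenyl]cyclohex-2-en-1-yl}phenyl pivalate F4 (either carbinol epimer). Oxidation with Dess–Martin periodinane returns to the route at diketone 20.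

**Step 15.** Ozone may attack the electron-rich alkoxyarenes once the alkene is consumed, and the two α-aryl aldehyde centres (C2 and C2') may epimerise through enolisation during work-up.

Fallback: two-stage cleavage without ozone. Starting from cyclohexene 22, dihydroxylation with OsO4 (cat.) and N-methylmorpholine N-oxide on the ring face opposite the two aryl groups should give [(1R,2R,3R,4R,5S,6S)-3-[4-(benzyloxy)phenyl]-4,5-dihydroxy-6-(4-methoxyphenyl)cyclohexane-1,2-diyl]bis{[2,4-bis(benzyloxy)-6-fluorophenyl]methanone} F5, whose two new carbinol centres are lost on cleavage. Cleavage with NaIO4 in buffered aqueous THF returns to the route at dialdehyde 23, which is again oxidised at once.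

**Step 17.** The alkoxides needed for ring closure are those of β-hydroxy ketones, which can also rest as five-membered hemiketals on the more distant ketone. Retro-aldol fragmentation or dehydration may compete with substitution on a fluoroarene whose ketone activation is weakened by the two alkoxy donors. Once the cis unit is closed, prolonged contact with carbonate may epimerise C3.

Fallback: fluoride-triggered closure with no stoichiometric base. Starting from diol 25, silylation (Me3SiCl, imidazole) gives (2S,3S)-1,4-bis[2,4-bis(benzyloxy)-6-fluorophenyl]-2-{(R)-[4-(benzyloxy)phenyl](trimethylsilyloxy)methyl}-3-[(S)-(4-methoxyphenyl)(trimethylsilyloxy)methyl]butane-1,4-dione F6. Catalytic CsF in DMF should then release each alkoxide only transiently; the fluoride expelled in the substitution carries the chain and silicon leaves as Me3SiF. The sequence returns to the route at 26.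

## Further compounds

F1 | step 11 | (4R)-4-benzyl-3-[(2E)-4-[2,4-bis(benzyloxy)-6-fluorophenyl]-4-oxobut-2-enoyl]oxazolidin-2-one | O=C(/C=C/C(=O)c1c(F)cc(OCc2ccccc2)cc1OCc1ccccc1)N1[C@H](Cc2ccccc2)COC1=O
F2 | step 11 | (4R)-4-benzyl-3-{[(1R,2R,5S,6R)-6-[2,4-bis(benzyloxy)-6-fluorobenzoyl]-2-[4-(benzyloxy)phenyl]-5-[4-(pivaloyloxy)phenyl]cyclohex-3-en-1-yl]carbonyl}oxazolidin-2-one | CC(C)(C)C(=O)Oc1ccc([C@H]2C=C[C@@H](c3ccc(OCc4ccccc4)cc3)[C@@H](C(=O)N3[C@H](Cc4ccccc4)COC3=O)[C@@H]2C(=O)c2c(F)cc(OCc3ccccc3)cc2OCc2ccccc2)cc1
F3 | step 13 | 4-{(1S,4R,5R,6R)-6-[2,4-bis(benzyloxy)-6-fluorobenzoyl]-4-[4-(benzyloxy)phenyl]-5-formylcyclohex-2-en-1-yl}phenyl pivalate | CC(C)(C)C(=O)Oc1ccc([C@H]2C=C[C@@H](c3ccc(OCc4ccccc4)cc3)[C@@H](C=O)[C@@H]2C(=O)c2c(F)cc(OCc3ccccc3)cc2OCc2ccccc2)cc1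
F4 | step 13 | 4-{(1S,4R,5R,6R)-6-[2,4-bis(benzyloxy)-6-fluorobenzoyl]-5-{[2,4-bis(benzyloxy)-6-fluorophenyl](hydroxy)methyl}-4-[4-(benzyloxy)phenyl]cyclohex-2-en-1-yl}phenyl pivalate (carbinol centre undefined) | CC(C)(C)C(=O)Oc1ccc([C@H]2C=C[C@@H](c3ccc(OCc4ccccc4)cc3)[C@@H](C(O)c3c(F)cc(OCc4ccccc4)cc3OCc3ccccc3)[C@@H]2C(=O)c2c(F)cc(OCc3ccccc3)cc2OCc2ccccc2)cc1
F5 | step 15 | [(1R,2R,3R,4R,5S,6S)-3-[4-(benzyloxy)phenyl]-4,5-dihydroxy-6-(4-methoxyphenyl)cyclohexane-1,2-diyl]bis{[2,4-bis(benzyloxy)-6-fluorophenyl]methanone} (cis-diol of 22, hydroxyl groups on the face opposite the two aryl groups) | COc1ccc([C@H]2[C@H](O)[C@H](O)[C@@H](c3ccc(OCc4ccccc4)cc3)[C@@H](C(=O)c3c(F)cc(OCc4ccccc4)cc3OCc3ccccc3)[C@@H]2C(=O)c2c(F)cc(OCc3ccccc3)cc2OCc2ccccc2)cc1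
F6 | step 17 | (2S,3S)-1,4-bis[2,4-bis(benzyloxy)-6-fluorophenyl]-2-{(R)-[4-(benzyloxy)phenyl](trimethylsilyloxy)methyl}-3-[(S)-(4-methoxyphenyl)(trimethylsilyloxy)methyl]butane-1,4-dione | COc1ccc([C@@H](O[Si](C)(C)C)[C@@H](C(=O)c2c(F)cc(OCc3ccccc3)cc2OCc2ccccc2)[C@H](C(=O)c2c(F)cc(OCc3ccccc3)cc2OCc2ccccc2)[C@@H](O[Si](C)(C)C)c2ccc(OCc3ccccc3)cc2)cc1
A1 | alternative 1 | pentabenzyl ether of the target with C4 of unit A as a triisopropylsilyl-protected alcohol | COc1ccc([C@H]2Oc3cc(OCc4ccccc4)cc(OCc4ccccc4)c3[C@@H](O[Si](C(C)C)(C(C)C)C(C)C)[C@H]2[C@@H]2C(=O)c3c(OCc4ccccc4)cc(OCc4ccccc4)cc3O[C@H]2c2ccc(OCc3ccccc3)cc2)cc1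
A2 | alternative 1 | (2E)-3-[4-(benzyloxy)phenyl]-2-[5,7-bis(benzyloxy)-2-(4-methoxyphenyl)-4-(triisopropylsilyloxy)chroman-3-yl]prop-2-enoic acid, chromane configured as in A1 | COc1ccc([C@H]2Oc3cc(OCc4ccccc4)cc(OCc4ccccc4)c3[C@@H](O[Si](C(C)C)(C(C)C)C(C)C)[C@H]2/C(=C\c2ccc(OCc3ccccc3)cc2)C(O)=O)cc1
A3 | alternative 1 | 3,5-bis(benzyloxy)-2-(trimethylsilyl)phenyl trifluoromethanesulfonate | C[Si](C)(C)c1c(OS(=O)(=O)C(F)(F)F)cc(OCc2ccccc2)cc1OCc1ccccc1
A4 | alternative 2 | protected target with a tert-butyldimethylsilyl ether at O5 of unit A | COc1ccc([C@H]2Oc3cc(OCc4ccccc4)cc(O[Si](C)(C)C(C)(C)C)c3C(=O)[C@H]2[C@@H]2C(=O)c3c(OCc4ccccc4)cc(OCc4ccccc4)cc3O[C@H]2c2ccc(OCc3ccccc3)cc2)cc1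
A5 | alternative 2 | α-diazo ketone: 2-diazo-1-[4-(benzyloxy)-2-(tert-butyldimethylsilyloxy)-6-(4-methoxybenzyloxy)phenyl]-2-[(2R,3S)-5,7-bis(benzyloxy)-2-[4-(benzyloxy)phenyl]-4-oxochroman-3-yl]ethanone | COc1ccc(COc2cc(OCc3ccccc3)cc(O[Si](C)(C)C(C)(C)C)c2C(=O)C(=[N+]=[N-])[C@@H]2C(=O)c3c(OCc4ccccc4)cc(OCc4ccccc4)cc3O[C@H]2c2ccc(OCc3ccccc3)cc2)cc1
A6 | alternative 3 | tetrabenzyl ether of the target with the 4-hydroxyphenyl group free | COc1ccc([C@H]2Oc3cc(OCc4ccccc4)cc(OCc4ccccc4)c3C(=O)[C@H]2[C@@H]2C(=O)c3c(OCc4ccccc4)cc(OCc4ccccc4)cc3O[C@H]2c2ccc(O)cc2)cc1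
A7 | alternative 3 | cis-flavanone of unit A bearing at C3 the 1-[2,4-bis(benzyloxy)-6-hydroxyphenyl]-3-(4-hydroxyphenyl)-1-oxopropan-2-yl group, C3' configured as in A6 | COc1ccc([C@H]2Oc3cc(OCc4ccccc4)cc(OCc4ccccc4)c3C(=O)[C@H]2[C@@H](Cc2ccc(O)cc2)C(=O)c2c(O)cc(OCc3ccccc3)cc2OCc2ccccc2)cc1
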